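Numbering: the upper dihydrobenzofuran is O1, C2, C3, C3a, C4–C7, C7a (its benzene ring is ring A). The lower one is O1', C2', C3', C3a'–C7a' (its benzene ring is ring M, bonded to C2 through C7').
Enabling feature: ring A is a resorcinol in which C3a, flanked by the oxygenated carbons C4 and C7a, carries C3, while C6, para to C3a, carries the styryl group. A siloxyalkyne and a 3-substituted cyclobutenone deliver this 2,5-disubstituted resorcinol pattern directly.
Retrosynthetic cuts, in order: eight O–CH3 bonds; O1–C2; C3a–C4 and C7–C7a (ring A taken apart into an ynol silyl ether and a cyclobutenone); C2–C3; C7'–CHO; C2'–C3'.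
Forward order: lower furan ring (carbene C–H insertion on preformed ring M), C2–C3 chain coupling, ring A (benzannulation), upper furan ring (cationic O1–C2 closure), global demethylation.
Stereochemistry: C3' comes from a chiral dirhodium catalyst and C2' from acid equilibration to trans. C3 comes from a catalytic asymmetric alkynylation relayed through an allenylzinc, C2 from trans-selective closure under control of C3, and the E alkene from 4-methoxycinnamic acid.

Key step: step 16

Abbreviation: ArM = (2S,3S)-2-(2,4-dimethoxyphenyl)-3-(3,5-dimethoxyphenyl)-4-methoxy-2,3-dihydrobenzofuran-7-yl.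
Assumption: 3-ethoxycyclobut-2-en-1-one is taken as a catalogue chemical (otherwise it is one operation from ethoxyacetylene and ketene).
Assumption: the sense of induction of (S)-BINOL in step 8 is assigned by analogy with simpler substrates; if it proves opposite, the mirror-image ligand is used. In step 5 the enantiomer of Rh2(PTAD)4 is chosen to deliver (2R,3S)-11.

Step 1
Reactants: 1 3-bromo-2,6-dimethoxybenzoic acid; 2 1-bromo-3,5-dimethoxybenzene
Product: 5 (3-bromo-2,6-dimethoxyphenyl)(3,5-dimethoxyphenyl)methanone, via acid chloride 3 (not isolated), via arylmagnesium bromide 4 (not isolated)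
Conditions: 1, (COCl)2, cat. DMF, CH2Cl2, rt, evaporate; 2, Mg, THF, 40 °C; combine in THF, −78 → 0 °C
Reagents that add atoms: none
Why: Ketone synthesis by acylation of an aryl Grignard reagent with an acid chloride, which should stop at the ketone because the two ortho methoxy groups shield the carbonyl of 5 and ArMgBr does not exchange with an aryl bromide at this temperature.

Step 2
Reactants: 5 (3-bromo-2,6-dimethoxyphenyl)(3,5-dimethoxyphenyl)methanone
Product: 6 (3-bromo-2-hydroxy-6-methoxyphenyl)(3,5-dimethoxyphenyl)methanone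
Conditions: BCl3 (1.1 equiv), CH2Cl2, −78 → 0 °C; H2O
Reagents that add atoms: none
Why: Chelation-directed Lewis acid cleavage of an ortho-acyl aryl methyl ether, in which BCl3 bridges the ketone oxygen and an ortho methoxy oxygen and should dealkylate the methoxy group wedged between bromine and the carbonyl (twisted out of the ring plane and therefore the more basic one), the resulting boron chelate then shutting down a second cleavage.

Step 3
Reactants: 6 (3-bromo-2-hydroxy-6-methoxyphenyl)(3,5-dimethoxyphenyl)methanone; 7 (2,4-dimethoxyphenyl)methanol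
Product: 8 {3-bromo-2-[(2,4-dimethoxybenzyl)oxy]-6-methoxyphenyl}(3,5-dimethoxyphenyl)methanone
Conditions: PPh3, DIAD, THF, 0 °C → rt
Reagents that add atoms: none
Why: Mitsunobu etherification, which suits an acidic hydrogen-bonded phenol and a primary benzylic alcohol and avoids the unstable 2,4-dimethoxybenzyl halides.

Step 4
Reactants: 8 {3-bromo-2-[(2,4-dimethoxybenzyl)oxy]-6-methoxyphenyl}(3,5-dimethoxyphenyl)methanone
Product: 9 hydrazone of ketone 8 (E/Z mixture)
Conditions: N2H4·H2O (20 equiv), cat. AcOH, n-BuOH, 110 °C, sealed tube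
Reagents that add atoms: hydrazine NN
Why: Hydrazone condensation, slow at a di-ortho-substituted benzophenone and therefore driven by excess hydrazine and heat, to which the aryl bromide, the aryl ethers and the benzyl ether are inert.

Step 5
Reactants: 9 hydrazone of ketone 8
Product: 11 (2R,3S)-7-bromo-2-(2,4-dimethoxyphenyl)-3-(3,5-dimethoxyphenyl)-4-methoxy-2,3-dihydrobenzofuran (cis), via diaryldiazomethane 10 (not isolated)
Conditions: activated MnO2 (8 equiv), CH2Cl2, rt, filter; the appropriate enantiomer of Rh2(PTAD)4 (1 mol %; PTAD = (1-adamantyl)(phthalimido)acetate), CH2Cl2, 0 °C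
Reagents that add atoms: none
Why: Dehydrogenation of the hydrazone to the donor/donor diazo compound 10 followed by enantioselective intramolecular rhodium-carbene C–H insertion, in which the five-membered ring closes onto the hydridic 2,4-dimethoxybenzylic C–H (favoured over the OCH3 group on the other flank), the chiral carboxylate ligands set C3' as S and the concerted insertion places the two aryl groups cis (C2' R).

Step 6
Reactants: 11 (2R,3S)-7-bromo-2-(2,4-dimethoxyphenyl)-3-(3,5-dimethoxyphenyl)-4-methoxy-2,3-dihydrobenzofuran (cis)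
Product: 12 (2S,3S)-7-bromo-2-(2,4-dimethoxyphenyl)-3-(3,5-dimethoxyphenyl)-4-methoxy-2,3-dihydrobenzofuran (trans; ArM–Br)
Conditions: CF3CO2H (10 vol %), CH2Cl2 (dilute), 0 °C → rt
Reagents that add atoms: none
Why: Acid-catalysed epimerisation through reversible heterolysis of the O1'–C2' bond to a 2,4-dimethoxybenzylic cation, whose reclosure under thermodynamic control puts the C2' aryl group trans to the untouched C3' aryl group (C2' S).

Step 7
Reactants: 12 ArM–Br
Product: 14 (2S,3S)-2-(2,4-dimethoxyphenyl)-3-(3,5-dimethoxyphenyl)-4-methoxy-2,3-dihydrobenzofuran-7-carbaldehyde (ArM–CHO), via aryllithium 13 (not isolated)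
Conditions: n-BuLi (1.05 equiv), THF, −78 °C; DMF, −78 → 0 °C; H2O
Reagents that add atoms: N,N-dimethylformamide CN(C)C=O
Why: Bromine–lithium exchange, faster at −78 °C than any ortho-lithiation of the dimethoxyarenes, followed by formylation of the aryllithium with DMF.

Step 8
Reactants: 15 3,5-dimethoxybenzaldehyde; 16 ethynyl(trimethyl)silane
Product: 18 (R)-1-(3,5-dimethoxyphenyl)-3-(trimethylsilyl)prop-2-yn-1-ol, via alkynylzinc 17 (not isolated)
Conditions: 16, Et2Zn, toluene, 60 °C (sealed); (S)-BINOL (20 mol %), Ti(OiPr)4 (50 mol %), Et2O, rt; 15; H2O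
Reagents that add atoms: none
Why: Catalytic asymmetric addition of an alkynylzinc to an aromatic aldehyde under BINOL–titanium control, the (S)-ligand being expected to direct the alkynyl group to the Si face and so give the R carbinol.

Step 9
Reactants: 18 (R)-1-(3,5-dimethoxyphenyl)-3-(trimethylsilyl)prop-2-yn-1-ol
Product: 19 (S)-1-(3,5-dimethoxyphenyl)prop-2-yn-1-ol
Conditions: cat. K2CO3, MeOH, 0 °C → rt
Reagents that add atoms: none
Why: Base-catalysed methanolysis of the C(sp)–Si bond, too mild to touch the carbinol centre (the descriptor changes to S only because the priority of the alkynyl group drops).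

Step 10
Reactants: 19 (S)-1-(3,5-dimethoxyphenyl)prop-2-yn-1-ol
Product: 20 (S)-1-(3,5-dimethoxyphenyl)prop-2-yn-1-yl methanesulfonate
Conditions: MsCl, Et3N, CH2Cl2, −78 °C; cold aqueous work-up, used crude
Reagents that add atoms: methanesulfonyl chloride CS(=O)(=O)Cl
Why: O-Sulfonylation with retention at carbon, the meta methoxy groups giving no resonance help to ionisation, so that the benzylic propargylic mesylate should last until it is used crude in the next step.

Step 11
Reactants: 14 ArM–CHO; 20 (S)-1-(3,5-dimethoxyphenyl)prop-2-yn-1-yl methanesulfonate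
Product: 22 (1S,2R)-1-ArM-2-(3,5-dimethoxyphenyl)but-3-yn-1-ol (anti), via allenylzinc 21 (not isolated)
Conditions: Pd(OAc)2 (5 mol %), PPh3 (5 mol %), Et2Zn (3 equiv), 20 (1.5 equiv), THF, −78 → −20 °C; H2O
Reagents that add atoms: none
Why: Palladium-catalysed zinc umpolung of a propargylic mesylate, in which zerovalent palladium displaces mesylate in anti-SN2' fashion, Et2Zn transmetalates with retention to allenylzinc 21, and 21 adds to 14 through a cyclic SE2' transition state on its zinc-bearing face, so that C3 is set by the carbinol centre of 20 (net inversion of the C–O bond) and the anti C2 carbinol by the closed transition state, a C2 epimer being harmless because C2 is re-set in step 18.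

Step 12
Reactants: 22 (1S,2R)-1-ArM-2-(3,5-dimethoxyphenyl)but-3-yn-1-ol
Product: 23 (1S,2R)-1-ArM-1-(tert-butyldimethylsilyloxy)-2-(3,5-dimethoxyphenyl)but-3-yne
Conditions: TBSOTf, 2,6-lutidine, CH2Cl2, −78 → 0 °C
Reagents that add atoms: tert-butyldimethylsilyl triflate CC(C)(C)[Si](C)(C)OS(=O)(=O)C(F)(F)F
Why: Silylation of a hindered secondary alcohol with a silyl triflate under buffered conditions, needed because a free hydroxyl would quench the acetylide, the ynol ether and the ketenes of the following steps.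

Step 13
Reactants: 23 (1S,2R)-1-ArM-1-(tert-butyldimethylsilyloxy)-2-(3,5-dimethoxyphenyl)but-3-yne
Product: 26 (1S,2S)-1-ArM-1-(tert-butyldimethylsilyloxy)-2-(3,5-dimethoxyphenyl)-4-(triisopropylsilyloxy)but-3-yne, via lithium acetylide 24 (not isolated), via lithium ynolate 25 (not isolated)
Conditions: n-BuLi (1.0 equiv), THF, −78 °C; t-BuOOLi (from t-BuOOH and LiN(SiMe3)2), −78 → 0 °C; TIPSOTf, −78 → 0 °C
Reagents that add atoms: tert-butyl hydroperoxide CC(C)(C)OO; triisopropylsilyl triflate CC(C)[Si](C(C)C)(C(C)C)OS(=O)(=O)C(F)(F)F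
Why: Oxidation of a lithium acetylide by lithium tert-butyl peroxide to the lithium ynolate and O-silylation of the latter with the bulky hard electrophile TIPSOTf, a known entry to triisopropylsiloxyalkynes in which one equivalent of n-BuLi at −78 °C removes only the acetylenic proton and leaves C3–H alone.

Step 14
Reactants: 27 (E)-4-methoxycinnamic acid
Product: 28 (E)-1-(2-bromovinyl)-4-methoxybenzene
Conditions: NBS, LiOAc (10 mol %), MeCN–H2O, rt
Reagents that add atoms: N-bromosuccinimide O=C1CCC(=O)N1Br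
Why: Catalytic Hunsdiecker-type bromodecarboxylation, which works best for electron-rich cinnamic acids and gives the E bromide.

Step 15
Reactants: 28 (E)-1-(2-bromovinyl)-4-methoxybenzene; 29 3-ethoxycyclobut-2-en-1-one
Product: 32 3-[(E)-4-methoxystyryl]cyclobut-2-en-1-one, via styryllithium 30 (not isolated), via tertiary carbinol 31 (not isolated)
Conditions: t-BuLi (2 equiv), Et2O, −78 °C; 29, −78 °C; 1 M HCl, 0 °C
Reagents that add atoms: none
Why: Bromine–lithium exchange with retention of alkene geometry, 1,2-addition to the vinylogous ester and acid-induced loss of ethanol with carbonyl transposition (Stork–Danheiser type sequence), the standard route from 29 to 3-substituted cyclobutenones.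

Step 16
Reactants: 26 (1S,2S)-1-ArM-1-(tert-butyldimethylsilyloxy)-2-(3,5-dimethoxyphenyl)-4-(triisopropylsilyloxy)but-3-yne; 32 3-[(E)-4-methoxystyryl]cyclobut-2-en-1-one
Product: 37 2-[(1S,2S)-2-ArM-2-(tert-butyldimethylsilyloxy)-1-(3,5-dimethoxyphenyl)ethyl]-5-[(E)-4-methoxystyryl]-3-(triisopropylsilyloxy)phenol, via vinylketene 33 (not isolated), via cyclobutenone adduct 34 (not isolated), via dienylketene 35 (not isolated), via cyclohexadienone 36 (not isolated)
Conditions: 26 (1 equiv), 32 (2 equiv, added in four portions), toluene, 80 °C then 110 °C, sealed tube, Ar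
Reagents that add atoms: none
Why: Heating opens 32 by 4π electrocyclic cleavage of the bond that becomes C4–C5 to vinylketene 33, whose C=C=O unit adds [2+2] to the electron-rich triple bond of 26 (new bonds C3a–C4 and C7–C7a) to give cyclobutenone 34, and a second 4π opening (C4–C7) gives dienylketene 35. Ring A, the only ring closed, forms by thermal disrotatory 6π electrocyclisation of 35 (C4–C5) to dienone 36, which tautomerises to phenol 37. The closest known reaction is the Danheiser benzannulation of 3-substituted cyclobutenones with triisopropylsiloxyalkynes to resorcinol monosilyl ethers, which tolerates a secondary stereogenic propargylic carbon. The regioselectivity needed is secured by polarity, since the ynol ether carbon remote from oxygen (future C3a) is the nucleophilic one and bonds to the ketene carbonyl carbon (future C4), so that C3 ends between OH and OTIPS and the styryl group para to it. No stereocentre of 37 is created (the ring stereocentre of 34 is lost again), and C3, C2, C2' and C3' persist because the medium is neutral and aprotic and C3–H takes no part. The chemoselectivity needed is capture of 33 by 26 rather than by itself, helped by adding 32 in portions, by the cross-conjugated position of the styryl group, which cannot join a 6π closure, and by the TBS ether, which keeps a hydroxyl away from ketenes and ynol ether.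

Step 17
Reactants: 37 2-[(1S,2S)-2-ArM-2-(tert-butyldimethylsilyloxy)-1-(3,5-dimethoxyphenyl)ethyl]-5-[(E)-4-methoxystyryl]-3-(triisopropylsilyloxy)phenol
Product: 38 2-[(1S,2S)-2-ArM-1-(3,5-dimethoxyphenyl)-2-hydroxyethyl]-5-[(E)-4-methoxystyryl]benzene-1,3-diol
Conditions: n-Bu4NF (3 equiv), THF, 0 °C → rt; H2O
Reagents that add atoms: none
Why: Fluoride-induced cleavage of the aryl TIPS ether and the benzylic TBS ether, with methyl ethers, stilbene and stereocentres untouched under these non-acidic conditions.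

Step 18
Reactants: 38 2-[(1S,2S)-2-ArM-1-(3,5-dimethoxyphenyl)-2-hydroxyethyl]-5-[(E)-4-methoxystyryl]benzene-1,3-diol
Product: 39 (2S,3S)-2-ArM-3-(3,5-dimethoxyphenyl)-6-[(E)-4-methoxystyryl]-2,3-dihydrobenzofuran-4-ol
Conditions: CF3CO2H (2 equiv), CH2Cl2, −20 → 0 °C
Reagents that add atoms: none
Why: Acid-catalysed cyclodehydration (SN1, 5-exo-trig capture of a cation) in which the C2 carbinol ionises easily because O1' is ortho and the C4' methoxy group para on ring M, either of the two equivalent ring A hydroxyls attacks, and the C3 aryl group steers ArM to the opposite face, so that the trans ring with C2 S results whatever the carbinol configuration was.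

Step 19
Reactants: 39 (2S,3S)-2-ArM-3-(3,5-dimethoxyphenyl)-6-[(E)-4-methoxystyryl]-2,3-dihydrobenzofuran-4-ol
Product: 40 gnetumontanin B, (2S,3S,2'S,3'S)
Conditions: BBr3 (excess), CH2Cl2, −78 °C → rt; H2O, 0 °C
Reagents that add atoms: none
Why: Lewis acid cleavage of aryl methyl ethers with BBr3, the usual last step for methylated stilbenoid oligomers, in which any reversible opening of the two trans dihydrofuran rings should return to the same trans isomers because C3 and C3' are not affected.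

Compound list
1 | 3-bromo-2,6-dimethoxybenzoic acid | COc1ccc(Br)c(OC)c1C(=O)O | starting material
2 | 1-bromo-3,5-dimethoxybenzene | COc1cc(Br)cc(OC)c1 | starting material
3 | 3-bromo-2,6-dimethoxybenzoyl chloride | COc1ccc(Br)c(OC)c1C(=O)Cl | intermediate
4 | 3,5-dimethoxyphenylmagnesium bromide | COc1cc([Mg]Br)cc(OC)c1 | intermediate
5 | (3-bromo-2,6-dimethoxyphenyl)(3,5-dimethoxyphenyl)methanone | COc1cc(cc(OC)c1)C(=O)c1c(OC)ccc(Br)c1OC | intermediate
6 | (3-bromo-2-hydroxy-6-methoxyphenyl)(3,5-dimethoxyphenyl)methanone | COc1cc(cc(OC)c1)C(=O)c1c(OC)ccc(Br)c1O | intermediate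
7 | (2,4-dimethoxyphenyl)methanol | COc1ccc(CO)c(OC)c1 | starting material
8 | {3-bromo-2-[(2,4-dimethoxybenzyl)oxy]-6-methoxyphenyl}(3,5-dimethoxyphenyl)methanone | COc1cc(cc(OC)c1)C(=O)c1c(OC)ccc(Br)c1OCc1ccc(OC)cc1OC | intermediate
9 | hydrazone of ketone 8 (E/Z mixture) | COc1cc(cc(OC)c1)C(=NN)c1c(OC)ccc(Br)c1OCc1ccc(OC)cc1OC | intermediate
10 | diaryldiazomethane derived from 9 | COc1cc(cc(OC)c1)C(=[N+]=[N-])c1c(OC)ccc(Br)c1OCc1ccc(OC)cc1OC | intermediate
11 | (2R,3S)-7-bromo-2-(2,4-dimethoxyphenyl)-3-(3,5-dimethoxyphenyl)-4-methoxy-2,3-dihydrobenzofuran (cis) | Brc1ccc(OC)c2c1O[C@@H](c1ccc(OC)cc1OC)[C@H]2c1cc(OC)cc(OC)c1 | intermediate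
12 | (2S,3S)-7-bromo-2-(2,4-dimethoxyphenyl)-3-(3,5-dimethoxyphenyl)-4-methoxy-2,3-dihydrobenzofuran (trans, ArM–Br) | Brc1ccc(OC)c2c1O[C@H](c1ccc(OC)cc1OC)[C@H]2c1cc(OC)cc(OC)c1 | intermediate
13 | ArM–Li (7-lithio derivative of 12) | [Li]c1ccc(OC)c2c1O[C@H](c1ccc(OC)cc1OC)[C@H]2c1cc(OC)cc(OC)c1 | intermediate
14 | (2S,3S)-2-(2,4-dimethoxyphenyl)-3-(3,5-dimethoxyphenyl)-4-methoxy-2,3-dihydrobenzofuran-7-carbaldehyde (ArM–CHO) | O=Cc1ccc(OC)c2c1O[C@H](c1ccc(OC)cc1OC)[C@H]2c1cc(OC)cc(OC)c1 | intermediate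
15 | 3,5-dimethoxybenzaldehyde | COc1cc(C=O)cc(OC)c1 | starting material
16 | ethynyl(trimethyl)silane | C#C[Si](C)(C)C | starting material
17 | ethyl[(trimethylsilyl)ethynyl]zinc | CC[Zn]C#C[Si](C)(C)C | intermediate
18 | (R)-1-(3,5-dimethoxyphenyl)-3-(trimethylsilyl)prop-2-yn-1-ol | C[Si](C)(C)C#C[C@@H](c1cc(OC)cc(OC)c1)O | intermediate
19 | (S)-1-(3,5-dimethoxyphenyl)prop-2-yn-1-ol | C#C[C@@H](c1cc(OC)cc(OC)c1)O | intermediate
20 | (S)-1-(3,5-dimethoxyphenyl)prop-2-yn-1-yl methanesulfonate | C#C[C@@H](c1cc(OC)cc(OC)c1)OS(C)(=O)=O | intermediate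
21 | (aS)-[3-(3,5-dimethoxyphenyl)propa-1,2-dien-1-yl](ethyl)zinc | CC[Zn]C([H])=[C@@]=C([H])c1cc(OC)cc(OC)c1 | intermediate
22 | (1S,2R)-1-ArM-2-(3,5-dimethoxyphenyl)but-3-yn-1-ol (anti) | C#C[C@H](c1cc(OC)cc(OC)c1)[C@H](O)c1ccc(OC)c2c1O[C@H](c1ccc(OC)cc1OC)[C@H]2c1cc(OC)cc(OC)c1 | intermediate
23 | (1S,2R)-1-ArM-1-(tert-butyldimethylsilyloxy)-2-(3,5-dimethoxyphenyl)but-3-yne | C#C[C@H](c1cc(OC)cc(OC)c1)[C@H](O[Si](C)(C)C(C)(C)C)c1ccc(OC)c2c1O[C@H](c1ccc(OC)cc1OC)[C@H]2c1cc(OC)cc(OC)c1 | intermediate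
24 | lithium acetylide of 23 | [Li]C#C[C@H](c1cc(OC)cc(OC)c1)[C@H](O[Si](C)(C)C(C)(C)C)c1ccc(OC)c2c1O[C@H](c1ccc(OC)cc1OC)[C@H]2c1cc(OC)cc(OC)c1 | intermediate
25 | lithium ynolate derived from 24 | [Li]OC#C[C@H](c1cc(OC)cc(OC)c1)[C@H](O[Si](C)(C)C(C)(C)C)c1ccc(OC)c2c1O[C@H](c1ccc(OC)cc1OC)[C@H]2c1cc(OC)cc(OC)c1 | intermediate
26 | (1S,2S)-1-ArM-1-(tert-butyldimethylsilyloxy)-2-(3,5-dimethoxyphenyl)-4-(triisopropylsilyloxy)but-3-yne | CC(C)[Si](C(C)C)(C(C)C)OC#C[C@H](c1cc(OC)cc(OC)c1)[C@H](O[Si](C)(C)C(C)(C)C)c1ccc(OC)c2c1O[C@H](c1ccc(OC)cc1OC)[C@H]2c1cc(OC)cc(OC)c1 | intermediate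
27 | (E)-4-methoxycinnamic acid | COc1ccc(/C=C/C(=O)O)cc1 | starting material
28 | (E)-1-(2-bromovinyl)-4-methoxybenzene | COc1ccc(/C=C/Br)cc1 | intermediate
29 | 3-ethoxycyclobut-2-en-1-one | CCOC1=CC(=O)C1 | starting material
30 | (E)-2-(4-methoxyphenyl)vinyllithium | COc1ccc(/C=C/[Li])cc1 | intermediate
31 | 3-ethoxy-1-[(E)-4-methoxystyryl]cyclobut-2-en-1-ol (racemic, shown protonated) | COc1ccc(/C=C/C2(O)C=C(OCC)C2)cc1 | intermediate
32 | 3-[(E)-4-methoxystyryl]cyclobut-2-en-1-one | COc1ccc(/C=C/C2=CC(=O)C2)cc1 | intermediate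
33 | (E)-5-(4-methoxyphenyl)-3-methylidenepenta-1,4-dien-1-one (vinylketene) | COc1ccc(/C=C/C(=C)C=C=O)cc1 | intermediate
34 | [2+2] adduct: 2-(C3 side chain)-3-(triisopropylsilyloxy)-4-[(E)-4-(4-methoxyphenyl)buta-1,3-dien-2-yl]cyclobut-2-en-1-one (epimers at ring C4) | O=C1C(=C(O[Si](C(C)C)(C(C)C)C(C)C)C1C(=C)/C=C/c1ccc(OC)cc1)[C@H](c1cc(OC)cc(OC)c1)[C@H](O[Si](C)(C)C(C)(C)C)c1ccc(OC)c2c1O[C@H](c1ccc(OC)cc1OC)[C@H]2c1cc(OC)cc(OC)c1 | intermediate
35 | dienylketene from ring opening of 34 (ketene carbon and methylidene-bearing carbon cis on the siloxy alkene) | O=C=C(/C(O[Si](C(C)C)(C(C)C)C(C)C)=C\C(=C)/C=C/c1ccc(OC)cc1)[C@H](c1cc(OC)cc(OC)c1)[C@H](O[Si](C)(C)C(C)(C)C)c1ccc(OC)c2c1O[C@H](c1ccc(OC)cc1OC)[C@H]2c1cc(OC)cc(OC)c1 | intermediate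
36 | cyclohexa-2,4-dien-1-one tautomer of 37 | O=C1CC(/C=C/c2ccc(OC)cc2)=CC(O[Si](C(C)C)(C(C)C)C(C)C)=C1[C@H](c1cc(OC)cc(OC)c1)[C@H](O[Si](C)(C)C(C)(C)C)c1ccc(OC)c2c1O[C@H](c1ccc(OC)cc1OC)[C@H]2c1cc(OC)cc(OC)c1 | intermediate
37 | 2-[(1S,2S)-2-ArM-2-(tert-butyldimethylsilyloxy)-1-(3,5-dimethoxyphenyl)ethyl]-5-[(E)-4-methoxystyryl]-3-(triisopropylsilyloxy)phenol | COc1ccc(/C=C/c2cc(O)c([C@H](c3cc(OC)cc(OC)c3)[C@H](O[Si](C)(C)C(C)(C)C)c3ccc(OC)c4c3O[C@H](c3ccc(OC)cc3OC)[C@H]4c3cc(OC)cc(OC)c3)c(O[Si](C(C)C)(C(C)C)C(C)C)c2)cc1 | intermediate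
38 | 2-[(1S,2S)-2-ArM-1-(3,5-dimethoxyphenyl)-2-hydroxyethyl]-5-[(E)-4-methoxystyryl]benzene-1,3-diol | COc1ccc(/C=C/c2cc(O)c([C@H](c3cc(OC)cc(OC)c3)[C@H](O)c3ccc(OC)c4c3O[C@H](c3ccc(OC)cc3OC)[C@H]4c3cc(OC)cc(OC)c3)c(O)c2)cc1 | intermediate
39 | (2S,3S)-2-ArM-3-(3,5-dimethoxyphenyl)-6-[(E)-4-methoxystyryl]-2,3-dihydrobenzofuran-4-ol (octamethyl ether of the target) | COc1ccc(/C=C/c2cc(O)c3c(c2)O[C@H](c2ccc(OC)c4c2O[C@H](c2ccc(OC)cc2OC)[C@H]4c2cc(OC)cc(OC)c2)[C@H]3c2cc(OC)cc(OC)c2)cc1 | intermediate
40 | gnetumontanin B, (2S,3S,2'S,3'S) | Oc1ccc(/C=C/c2cc(O)c3c(c2)O[C@H](c2ccc(O)c4c2O[C@H](c2ccc(O)cc2O)[C@H]4c2cc(O)cc(O)c2)[C@H]3c2cc(O)cc(O)c2)cc1 | target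

Total step count: 19. Longest linear sequence: 14 (steps 1–7, 11–13, 16–19).

Steps most likely to fail

1) Step 11. The aryl-substituted allenylzinc may lose its axial configuration by metallotropic equilibration through the propargylzinc form. The benzylic propargylic mesylate may also ionise or exchange with chloride before oxidative addition. Either process would erode the configuration at C3. The fallback sets out from 19 and comes back at 22. Acylation of 19 with methyl chloroformate and pyridine gives methyl (S)-1-(3,5-dimethoxyphenyl)prop-2-yn-1-yl carbonate F1. Anti-SN2' borylation with B2pin2, CuCl, KOt-Bu and Xantphos in THF gives the isolable and configurationally stable (aS)-allenylboronic acid pinacol ester F2. This reagent adds to 14 in toluene at 50 °C (catalytic diphenyl phosphate) through the same closed SE2' arrangement, and hydrolytic work-up gives 22.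

2) Step 16. Self-condensation or oligomerisation of the cross-conjugated styryl vinylketene, or cycloaddition of the dienone unit of the cyclobutenone, may outrun the slow capture by the sterically shielded ynol ether. The fallback sets out from 29 and 26 and comes back at 37. It keeps the same annulation but carries the two-carbon bridge as an alkyne. Purchased 1-ethynyl-4-methoxybenzene F3 is lithiated (n-BuLi, THF, −78 °C) and added to 29 to give 3-ethoxy-1-[(4-methoxyphenyl)ethynyl]cyclobut-2-en-1-ol F4. Dilute HCl converts this into 3-[(4-methoxyphenyl)ethynyl]cyclobut-2-en-1-one F5. Heating F5 with 26 in toluene gives the diarylacetylene analogue of 37 F6. Semi-hydrogenation (H2, Pd/CaCO3 poisoned with Pb(OAc)2, quinoline) gives the (Z)-stilbene isomer of 37 F7. Radical isomerisation with catalytic PhSSPh in refluxing THF then gives 37.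

3) Step 19. Lewis acid opening of the two dihydrofuran rings at C2 and C2', followed by proton loss or Friedel–Crafts capture, may compete with ether cleavage, and the cleavage of eight ethers may stay incomplete. The fallback sets out from 39 and comes back at 40. The methyl groups are removed by SN2 attack of NaSEt in DMF at 130 °C, so that no benzylic cation can form. The crude polyphenol is acetylated (Ac2O, pyridine) to gnetumontanin B nonaacetate F8, which can be purified on silica. Methanolysis with catalytic K2CO3 in MeOH under argon releases 40.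

Further compounds
F1 | step 11 | methyl (S)-1-(3,5-dimethoxyphenyl)prop-2-yn-1-yl carbonate | C#C[C@@H](c1cc(OC)cc(OC)c1)OC(=O)OC
F2 | step 11 | (aS)-2-[3-(3,5-dimethoxyphenyl)propa-1,2-dien-1-yl]-4,4,5,5-tetramethyl-1,3,2-dioxaborolane | CC1(C)OB(OC1(C)C)C([H])=[C@@]=C([H])c1cc(OC)cc(OC)c1
F3 | step 16 | 1-ethynyl-4-methoxybenzene | C#Cc1ccc(OC)cc1
F4 | step 16 | 3-ethoxy-1-[(4-methoxyphenyl)ethynyl]cyclobut-2-en-1-ol (racemic) | CCOC1=CC(O)(C#Cc2ccc(OC)cc2)C1
F5 | step 16 | 3-[(4-methoxyphenyl)ethynyl]cyclobut-2-en-1-one | COc1ccc(C#CC2=CC(=O)C2)cc1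
F6 | step 16 | 2-[(1S,2S)-2-ArM-2-(tert-butyldimethylsilyloxy)-1-(3,5-dimethoxyphenyl)ethyl]-5-[(4-methoxyphenyl)ethynyl]-3-(triisopropylsilyloxy)phenol | COc1ccc(C#Cc2cc(O)c([C@H](c3cc(OC)cc(OC)c3)[C@H](O[Si](C)(C)C(C)(C)C)c3ccc(OC)c4c3O[C@H](c3ccc(OC)cc3OC)[C@H]4c3cc(OC)cc(OC)c3)c(O[Si](C(C)C)(C(C)C)C(C)C)c2)cc1
F7 | step 16 | (Z)-stilbene isomer of 37 | COc1ccc(/C=C\c2cc(O)c([C@H](c3cc(OC)cc(OC)c3)[C@H](O[Si](C)(C)C(C)(C)C)c3ccc(OC)c4c3O[C@H](c3ccc(OC)cc3OC)[C@H]4c3cc(OC)cc(OC)c3)c(O[Si](C(C)C)(C(C)C)C(C)C)c2)cc1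
F8 | step 19 | gnetumontanin B nonaacetate | CC(=O)Oc1ccc(/C=C/c2cc(OC(C)=O)c3c(c2)O[C@H](c2ccc(OC(C)=O)c4c2O[C@H](c2ccc(OC(C)=O)cc2OC(C)=O)[C@H]4c2cc(OC(C)=O)cc(OC(C)=O)c2)[C@H]3c2cc(OC(C)=O)cc(OC(C)=O)c2)cc1
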